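The reading comes at 12 h, and the next flask is to be charged by one of two recipes: amber feeds the free monomer over 12 h, green over 8.0 h.

| flask | free monomer | transfer agent | initiator | remark | time |
|---|---|---|---|---|---|
| epsilon | 17 mM (fed, over 12 h) | 1.1 mM | 0.70 mM | run made earlier |  |
| gamma | 17 mM (fed, over 12 h) | 2.5 mM | 0.70 mM | run made earlier |  |
| amber | 17 mM (fed, over 12 h) | 1.70 mM | 0.70 mM |  | 12 h |
| green | 17 mM (fed, over 8.0 h) | 1.70 mM | 0.70 mM |  | 12 h |

- epsilon (time / h: monomer in chains / %, free monomer / %): 0.500: 2, 5; 1.33: 2, 9; 3.00: 4, 25; 8.00: 18, 50
- gamma (time / h: monomer in chains / %, free monomer / %): 2.00: 0, 18; 4.00: 4, 32; 5.00: 6, 36; 8.00: 15, 51

(standard deviation of a reading: 1.5 percentage points)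

- which of the two ends with the longer chains by the average number of monomer units in a chain (chains begun, living or dead) ("neither" if they lie within 10%) (amber / green / neither)
- average number of monomer units in a chain (chains begun, living or dead) at the end, amber
- average number of monomer units in a chain (chains begun, living or dead) at the end, green

- the average divides the monomer in chains by the number of chains begun, living and dead together
- the numbers in the tables scatter with a standard deviation of 1.5 percentage points
- reactions considered so far: free monomer + initiator -> living end + monomer in chains; free monomer + living end -> monomer in chains + living end; living end + transfer agent -> dead chain; initiator + monomer in chains -> spent initiator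
- the earlier runs do not show the number of chains; that part of a forecast is a guess
- percentages count the whole charge, also what has not yet gone in

The average length is a quotient, so it splits into three factors. The first is the charge ratio, free monomer charged per initiator charged, 24.3, the same for amber and green. The second is the fraction of the monomer charge in chains, and the third divides by chains begun as a fraction of the initiator charge.

For the second factor, the concentration to watch is that of the living ends. If it holds nearly steady, uptake is pseudo-first-order in free monomer. Monomer gained by the chains per hour, divided by the mean free monomer, reads 0.0747 /h in the epsilon run between 3.00 h and 8.00 h, and 0.0663 /h in the gamma run between 4.00 h and 8.00 h. Amber's 1.70 mM of transfer agent lies between their 1.1 mM and 2.5 mM, so this reckoning takes the mean, 0.0705 /h. Run through each feed, that puts 32.5% of the charge in chains for amber and 42.3% for green at 12 h.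

The earlier runs do not show the third factor, so the guess here is one chain per initiator charged. The lengths are then 7.90 for amber and 10.3 for green. With the same guessed divisor for both, this reckoning puts green ahead by 30.2%, more than the 10% margin, so green is the recipe to charge.

The forecast also names green, but at longer lengths: 14 for amber and 16 for green. Of its divisor it says: “Chain count is the guess.”

The flasks end with green longer, at 9.37 for amber and 12.1 for green.

    free monomer + initiator → living end + monomer in chains (k = 31.3 /M/h)
    free monomer + living end → monomer in chains + living end, rate k2*[living end]*[free monomer] (k = 379 /M/h)
    living end + transfer agent → dead chain (kL = 178 /M/h)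
    initiator + monomer in chains → spent initiator (k = 2.02 /M/h)

In amber at 12.0 h, 34.9% of the charge stands in chains. Chains begun, living and dead, come to 0.633 mM, against the forecast's 0.4 mM, and that is 90.4% of the initiator charge. The charge ratio then gives 9.37. A neighbour like amber but charged with 10 mM of free monomer has a charge ratio of 14.3, and the reckoning made for amber, with 32.5% of the charge in chains and one chain per initiator charged, gives it a length of 4.64. That neighbour ends with 31.7% of its charge in chains, chains begun at 77.1% of the initiator charge, and an average length of 5.87.

The earlier runs and the new flask stem from a simulated flask from invented constants; the scatter is artificial.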